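**Assumption:** the target SMILES contains no stereocentre or stereogenic double bond, so the compound is achiral and no enantiocontrol is needed.

**Retrosynthetic overview**
1. Target 10 ⇐ phenolic ethyl dihydrocinnamate 9 by ester reduction.
2. 9 ⇐ O-benzyl cinnamate 7: one hydrogenation saturates the C=C and removes the benzyl group. 7 ⇐ aldehyde 5 by a two-carbon Wittig extension.
3. 5 ⇐ diaryl ether C–O disconnection (Ullmann coupling) into O-benzyl-5-iodovanillin 3 and 2,6-dimethoxy-4-propylphenol 4.
4. No ring is formed: both benzene rings are bought (ring B as 5-iodovanillin 1, ring A as phenol 4) and are joined through the ether oxygen in step 2.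

**Route**

Step 1
Reactants: 1 5-iodovanillin (4-hydroxy-3-iodo-5-methoxybenzaldehyde); 2 benzyl bromide
Product: 3 4-(benzyloxy)-3-iodo-5-methoxybenzaldehyde
Conditions: BnBr (1.2 eq), K2CO3 (1.5 eq), DMF, rt → 50 °C
Reagents that add atoms: benzyl bromide (2), BrCc1ccccc1
Why: Williamson ether synthesis on the acidic vanillin-type phenol masks the OH so that it can neither compete as a nucleophile nor deactivate the aryl iodide in the coupling; no stereocentre is formed.

Step 2
Reactants: 3 4-(benzyloxy)-3-iodo-5-methoxybenzaldehyde; 4 2,6-dimethoxy-4-propylphenol (1.3 eq)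
Product: 5 4-(benzyloxy)-3-(2,6-dimethoxy-4-propylphenoxy)-5-methoxybenzaldehyde
Conditions: CuI (10 mol%), picolinic acid (20 mol%), K3PO4 (2 eq), DMSO, 90 °C, Ar
Reagents that add atoms: 2,6-dimethoxy-4-propylphenol (4), CCCc1cc(OC)c(O)c(OC)c1
Why: Ligand-accelerated Ullmann diaryl ether coupling with a Cu(I)/picolinate catalyst tolerates ortho substituents on both partners, and the non-enolisable aldehyde and the benzyl ether are stable to K3PO4; no stereocentre is formed.

Step 3
Reactants: 5 4-(benzyloxy)-3-(2,6-dimethoxy-4-propylphenoxy)-5-methoxybenzaldehyde; 6 ethyl (triphenylphosphoranylidene)acetate (1.2 eq)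
Product: 7 ethyl (E)-3-[4-(benzyloxy)-3-(2,6-dimethoxy-4-propylphenoxy)-5-methoxyphenyl]prop-2-enoate
Conditions: Ph3P=CHCO2Et, toluene, 100 °C
Reagents that add atoms: ethyl (triphenylphosphoranylidene)acetate (6), CCOC(=O)C=P(c1ccccc1)(c1ccccc1)c1ccccc1
Why: Wittig olefination with a stabilised ylide adds the two missing chain carbons at the right oxidation level; it is E-selective, but the alkene geometry is erased in the next step.

Step 4
Reactants: 7 ethyl (E)-3-[4-(benzyloxy)-3-(2,6-dimethoxy-4-propylphenoxy)-5-methoxyphenyl]prop-2-enoate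
Product: 9 ethyl 3-[3-(2,6-dimethoxy-4-propylphenoxy)-4-hydroxy-5-methoxyphenyl]propanoate, via saturated O-benzyl ester 8 (not isolated)
Conditions: H2 (1 atm), 10% Pd/C, EtOAc/EtOH 1:1, rt
Reagents that add atoms: none
Why: Catalytic hydrogenation first saturates the cinnamate C=C and then hydrogenolyses the benzyl ether, while the ester, the aryl methyl ethers and the diaryl ether are inert at room temperature; no stereocentre is formed.

Step 5
Reactants: 9 ethyl 3-[3-(2,6-dimethoxy-4-propylphenoxy)-4-hydroxy-5-methoxyphenyl]propanoate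
Product: 10 2-(2,6-dimethoxy-4-propylphenoxy)-4-(3-hydroxypropyl)-6-methoxyphenol (target, CNP0368877.0)
Conditions: LiAlH4 (2.5 eq), THF, 0 °C → rt; then H2O, aq. Rochelle salt
Reagents that add atoms: none
Why: Hydride reduction of the ester to the primary alcohol with LiAlH4 (one extra hydride equivalent is consumed by the phenol, which is regenerated on work-up) leaves all ether bonds untouched; no stereocentre is formed.

**Compound list**
1 | 5-iodovanillin (4-hydroxy-3-iodo-5-methoxybenzaldehyde) | COc1cc(C=O)cc(I)c1O | starting material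
2 | benzyl bromide | BrCc1ccccc1 | starting material
3 | 4-(benzyloxy)-3-iodo-5-methoxybenzaldehyde | COc1cc(C=O)cc(I)c1OCc1ccccc1 | intermediate
4 | 2,6-dimethoxy-4-propylphenol (4-propylsyringol) | CCCc1cc(OC)c(O)c(OC)c1 | starting material
5 | 4-(benzyloxy)-3-(2,6-dimethoxy-4-propylphenoxy)-5-methoxybenzaldehyde | CCCc1cc(OC)c(Oc2cc(C=O)cc(OC)c2OCc2ccccc2)c(OC)c1 | intermediate
6 | ethyl (triphenylphosphoranylidene)acetate | CCOC(=O)C=P(c1ccccc1)(c1ccccc1)c1ccccc1 | starting material
7 | ethyl (E)-3-[4-(benzyloxy)-3-(2,6-dimethoxy-4-propylphenoxy)-5-methoxyphenyl]prop-2-enoate | CCCc1cc(OC)c(Oc2cc(/C=C/C(=O)OCC)cc(OC)c2OCc2ccccc2)c(OC)c1 | intermediate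
8 | ethyl 3-[4-(benzyloxy)-3-(2,6-dimethoxy-4-propylphenoxy)-5-methoxyphenyl]propanoate (not isolated) | CCCc1cc(OC)c(Oc2cc(CCC(=O)OCC)cc(OC)c2OCc2ccccc2)c(OC)c1 | intermediate
9 | ethyl 3-[3-(2,6-dimethoxy-4-propylphenoxy)-4-hydroxy-5-methoxyphenyl]propanoate | CCCc1cc(OC)c(Oc2cc(CCC(=O)OCC)cc(OC)c2O)c(OC)c1 | intermediate
10 | 2-(2,6-dimethoxy-4-propylphenoxy)-4-(3-hydroxypropyl)-6-methoxyphenol | CCCc1cc(OC)c(Oc2cc(CCCO)cc(OC)c2O)c(OC)c1 | target

**Total step count:** 5
**Longest linear sequence:** 5 steps (1 → 3 → 5 → 7 → 9 → 10)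

**Three steps most likely to fail, with fallbacks**

Step 2 (Ullmann coupling; the phenol is 2,6-disubstituted and the iodide carries an ortho benzyloxy group, so the coupling may stall). The fallback replaces the metal-catalysed coupling by an SNAr reaction and builds the ring-B substituents afterwards; it sets out from 4 and comes back to the route at 10. Phenol 4 is heated with purchased 2-fluoro-6-methoxybenzaldehyde (COc1cccc(F)c1C=O) and K2CO3 in DMF at 120 °C; substitution of the fluoride ortho to the formyl group gives 2-(2,6-dimethoxy-4-propylphenoxy)-6-methoxybenzaldehyde F1. Baeyer–Villiger (Dakin-type) oxidation with mCPBA in CH2Cl2 gives 2-(2,6-dimethoxy-4-propylphenoxy)-6-methoxyphenyl formate F2, which aqueous KOH in MeOH hydrolyses to 2-(2,6-dimethoxy-4-propylphenoxy)-6-methoxyphenol F3. O-Allylation with allyl bromide and K2CO3 in acetone gives 2-(allyloxy)-1-(2,6-dimethoxy-4-propylphenoxy)-3-methoxybenzene F4. Heating F4 in N,N-diethylaniline at 200 °C gives 4-allyl-2-(2,6-dimethoxy-4-propylphenoxy)-6-methoxyphenol F5 by a para-Claisen rearrangement; both ortho positions are blocked, and the intramolecular shift avoids electrophilic attack on the electron-rich ring A. Hydroboration of F5 with excess 9-BBN in THF followed by NaOH/H2O2 gives 10.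

Step 4 (hydrogenation/hydrogenolysis; the flanked benzyl ether may cleave slowly, or traces of copper, iodide or phosphorus compounds may poison the catalyst). The fallback uses no hydrogenation; it sets out from 7 and comes back to the route at 9. The benzyl ether of 7 is cleaved with BCl3 and pentamethylbenzene as cation scavenger in CH2Cl2 at −78 °C to give ethyl (E)-3-[3-(2,6-dimethoxy-4-propylphenoxy)-4-hydroxy-5-methoxyphenyl]prop-2-enoate F6. Conjugate reduction of F6 with NaBH4 and NiCl2·6H2O in EtOH at 0 °C then gives 9.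

Step 5 (LiAlH4 on a phenolic ester; insoluble aluminium phenoxides can stop the reduction or trap the product on work-up). The fallback goes through the acid and an electrophilic reductant; it sets out from 9 and comes back to the route at 10. Ester 9 is saponified with LiOH in THF/H2O and acidified to give 3-[3-(2,6-dimethoxy-4-propylphenoxy)-4-hydroxy-5-methoxyphenyl]propanoic acid F7. F7 is reduced with BH3·THF (0 °C → rt, MeOH quench), which reduces the carboxylic acid selectively, to give 10.

**Further compounds**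
F1 | step 2 | 2-(2,6-dimethoxy-4-propylphenoxy)-6-methoxybenzaldehyde | CCCc1cc(OC)c(Oc2cccc(OC)c2C=O)c(OC)c1
F2 | step 2 | 2-(2,6-dimethoxy-4-propylphenoxy)-6-methoxyphenyl formate | CCCc1cc(OC)c(Oc2cccc(OC)c2OC=O)c(OC)c1
F3 | step 2 | 2-(2,6-dimethoxy-4-propylphenoxy)-6-methoxyphenol | CCCc1cc(OC)c(Oc2cccc(OC)c2O)c(OC)c1
F4 | step 2 | 2-(allyloxy)-1-(2,6-dimethoxy-4-propylphenoxy)-3-methoxybenzene | CCCc1cc(OC)c(Oc2cccc(OC)c2OCC=C)c(OC)c1
F5 | step 2 | 4-allyl-2-(2,6-dimethoxy-4-propylphenoxy)-6-methoxyphenol | CCCc1cc(OC)c(Oc2cc(CC=C)cc(OC)c2O)c(OC)c1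
F6 | step 4 | ethyl (E)-3-[3-(2,6-dimethoxy-4-propylphenoxy)-4-hydroxy-5-methoxyphenyl]prop-2-enoate | CCCc1cc(OC)c(Oc2cc(/C=C/C(=O)OCC)cc(OC)c2O)c(OC)c1
F7 | step 5 | 3-[3-(2,6-dimethoxy-4-propylphenoxy)-4-hydroxy-5-methoxyphenyl]propanoic acid | CCCc1cc(OC)c(Oc2cc(CCC(=O)O)cc(OC)c2O)c(OC)c1
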